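## Retrosynthetic overview
1. The nitrogen ring is opened last. The C1–C8a bond and the C1 stereocentre come from a Bischler–Napieralski closure of an N-methylacetamide, followed by hydride delivery anti to the C3 methyl (cis).
2. The N-methyl group and the last O-methyl group come from one double methylation of a biaryl naphthol acetamide.
3. Key disconnection is the biaryl bond, which joins two carbons that are both π-nucleophilic. Naphthol C-4 is made electrophilic as an O-iodanyl naphthol (phenoxenium, a vinylogous enolonium) and is attacked by the 3,5-dimethoxyaryl unit.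
4. The naphthol comes from 2-methoxy-4-methylbenzoic acid by directed ortho-allylation and anionic ring closure. The chiral arene comes from 3,5-dimethoxyphenyl Grignard reagent and an (S)-alanine-derived N-Boc-aziridine, which supplies C3.
5. Ring order: second naphthalene ring, then the biaryl bond, then the tetrahydroisoquinoline ring.

Assumption: the SMILES fixes only C-1 (R) and C-3 (S, cis) and leaves the biaryl axis open. The axis is therefore not controlled, and the two rotational isomers can be separated by HPLC at the end if one is wanted.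

## Route

**Step 1**
Reactants: 1 1-bromo-3,5-dimethoxybenzene; 2 tert-butyl (S)-2-methylaziridine-1-carboxylate
Product: 4 tert-butyl (S)-[1-(3,5-dimethoxyphenyl)propan-2-yl]carbamate, via 3,5-dimethoxyphenylmagnesium bromide 3 (not isolated)
Conditions: Mg, THF, 40 °C; CuBr·SMe2 (10 mol %), 2, THF, −30 °C to rt; H2O quench
Reagents that add atoms: none
Why: Copper-catalysed SN2 ring opening of an activated aziridine by an aryl Grignard reagent occurs at the unsubstituted CH2, so the alanine-derived stereocentre is untouched and becomes C-3 (S).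

**Step 2**
Reactants: 4 tert-butyl (S)-[1-(3,5-dimethoxyphenyl)propan-2-yl]carbamate
Product: 6 (S)-N-[1-(3,5-dimethoxyphenyl)propan-2-yl]acetamide, via amine hydrochloride 5 (not isolated)
Conditions: 4 M HCl in dioxane, rt; evaporate; Ac2O, aq NaOH, CH2Cl2, 0 °C
Reagents that add atoms: acetic anhydride CC(=O)OC(C)=O
Why: Boc acidolysis with HCl (chosen to avoid tert-butylation of the electron-rich ring) followed by Schotten–Baumann N-acetylation leaves the stereocentre unaffected.

**Step 3**
Reactants: 7 2-methoxy-4-methylbenzoic acid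
Product: 9 N,N-diethyl-2-methoxy-4-methylbenzamide, via 2-methoxy-4-methylbenzoyl chloride 8 (not isolated)
Conditions: SOCl2, cat. DMF, toluene, 70 °C; evaporate; Et2NH, aq NaOH, CH2Cl2, 0 °C
Reagents that add atoms: diethylamine CCNCC
Why: Acid chloride formation and Schotten–Baumann amidation install the tertiary amide that directs the metalation in step 4 and acts as the internal acylating group in step 5.

**Step 4**
Reactants: 9 N,N-diethyl-2-methoxy-4-methylbenzamide; 10 allyl bromide
Product: 13 2-allyl-N,N-diethyl-6-methoxy-4-methylbenzamide, via ortho-lithiated amide 11 (not isolated), via arylmagnesium bromide 12 (not isolated)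
Conditions: s-BuLi, TMEDA, THF, −78 °C; MgBr2·OEt2, −78 °C to rt; 10, rt
Reagents that add atoms: none
Why: In this directed ortho-metalation the CONEt2 group, the strongest director present, sends s-BuLi to C-6, and transmetalation to magnesium allows clean allylation without halogen–metal exchange.

**Step 5**
Reactants: 13 2-allyl-N,N-diethyl-6-methoxy-4-methylbenzamide
Product: 14 8-methoxy-6-methylnaphthalen-1-ol
Conditions: LiN(i-Pr)2 (2.2 equiv), THF, −78 °C to rt; 1 M HCl
Reagents that add atoms: none
Why: In this anionic benzannulation of an o-allylbenzamide, deprotonation of the benzylic-allylic CH2 gives an allyl anion whose terminal carbon acylates on the neighbouring amide, and loss of diethylamide with tautomerisation gives the 1-naphthol with OH peri to OMe and the regiochemistry fixed by step 4.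

**Step 6 (key step)**
Reactants: 14 8-methoxy-6-methylnaphthalen-1-ol; 6 (S)-N-[1-(3,5-dimethoxyphenyl)propan-2-yl]acetamide
Product: 16 (S)-N-{1-[2-(4-hydroxy-5-methoxy-7-methylnaphthalen-1-yl)-3,5-dimethoxyphenyl]propan-2-yl}acetamide, via naphthyloxy-λ3-iodane 15 (not isolated)
Conditions: 6 (2.0 equiv, excess recovered), PhI(OCOCF3)2 (1.0 equiv, added over 1 h), (CF3)2CHOH/CH2Cl2 1:1, 4 Å MS, −20 °C to 0 °C
Reagents that add atoms: none
Why: Proposed new method: the naphthol exchanges a trifluoroacetate ligand on trivalent iodine to give 15, a phenoxenium (vinylogous enolonium) equivalent in which C-4, normally the nucleophilic para carbon, is electrophilic, so the likewise nucleophilic C-2 of 6 (para to one OMe, ortho to the other) attacks it in a Friedel–Crafts manner with reductive loss of PhI and rearomatisation, while the O-bound iodane and the peri OMe screen naphthol C-2, (CF3)2CHOH stabilises the cationic species and damps naphthol homocoupling, and excess 6 plus slow oxidant addition limit over-oxidation; the closest known reaction type is the hypervalent-iodine-mediated oxidative phenol–arene cross-coupling in fluorinated alcohols, not yet shown for a para-selective 1-naphthol coupling that builds a triply ortho-substituted biaryl; no stereocentre is formed or touched and the axis arises as a mixture.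

**Step 7**
Reactants: 16 (S)-N-{1-[2-(4-hydroxy-5-methoxy-7-methylnaphthalen-1-yl)-3,5-dimethoxyphenyl]propan-2-yl}acetamide
Product: 17 (S)-N-{1-[2-(4,5-dimethoxy-7-methylnaphthalen-1-yl)-3,5-dimethoxyphenyl]propan-2-yl}-N-methylacetamide
Conditions: NaH (2.5 equiv), MeI (3 equiv), DMF, 0 °C to rt
Reagents that add atoms: iodomethane CI
Why: NaH deprotonates both the naphthol OH and the amide NH, so one Williamson-type double alkylation installs the last O-methyl and the N-methyl, with no basic amine present to quaternise and no acidic C–H at the stereocentre.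

**Step 8**
Reactants: 17 (S)-N-{1-[2-(4,5-dimethoxy-7-methylnaphthalen-1-yl)-3,5-dimethoxyphenyl]propan-2-yl}-N-methylacetamide
Product: 19 (1R,3S)-5-(4,5-dimethoxy-7-methylnaphthalen-1-yl)-6,8-dimethoxy-1,2,3-trimethyl-1,2,3,4-tetrahydroisoquinoline (target), via N-methyl-3,4-dihydroisoquinolinium chloride 18 (not isolated)
Conditions: POCl3, MeCN, 80 °C; evaporate; NaBH4 (excess), MeOH, −78 °C to 0 °C
Reagents that add atoms: none
Why: Bischler–Napieralski cyclisation of the tertiary amide (chloroiminium attack at the only free position ortho to the side chain, activated by both OMe groups) gives iminium 18, in which allylic strain with N-Me holds the C-3 methyl pseudo-axial, so borohydride attacks C-1 from the opposite face and places the C-1 methyl cis to the C-3 methyl, which is (1R) from (3S).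

## Compound list
1 | 1-bromo-3,5-dimethoxybenzene | COc1cc(Br)cc(OC)c1 | starting material
2 | tert-butyl (S)-2-methylaziridine-1-carboxylate | C[C@H]1CN1C(=O)OC(C)(C)C | starting material
3 | 3,5-dimethoxyphenylmagnesium bromide | COc1cc([Mg]Br)cc(OC)c1 | intermediate
4 | tert-butyl (S)-[1-(3,5-dimethoxyphenyl)propan-2-yl]carbamate | C[C@@H](Cc1cc(OC)cc(OC)c1)NC(=O)OC(C)(C)C | intermediate
5 | (S)-1-(3,5-dimethoxyphenyl)propan-2-aminium chloride | C[C@@H](Cc1cc(OC)cc(OC)c1)[NH3+].[Cl-] | intermediate
6 | (S)-N-[1-(3,5-dimethoxyphenyl)propan-2-yl]acetamide | C[C@@H](Cc1cc(OC)cc(OC)c1)NC(C)=O | intermediate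
7 | 2-methoxy-4-methylbenzoic acid | COc1cc(C)ccc1C(=O)O | starting material
8 | 2-methoxy-4-methylbenzoyl chloride | COc1cc(C)ccc1C(=O)Cl | intermediate
9 | N,N-diethyl-2-methoxy-4-methylbenzamide | CCN(CC)C(=O)c1ccc(C)cc1OC | intermediate
10 | allyl bromide | C=CCBr | starting material
11 | N,N-diethyl-2-lithio-6-methoxy-4-methylbenzamide | CCN(CC)C(=O)c1c([Li])cc(C)cc1OC | intermediate
12 | [2-(diethylcarbamoyl)-3-methoxy-5-methylphenyl]magnesium bromide | CCN(CC)C(=O)c1c([Mg]Br)cc(C)cc1OC | intermediate
13 | 2-allyl-N,N-diethyl-6-methoxy-4-methylbenzamide | C=CCc1cc(C)cc(OC)c1C(=O)N(CC)CC | intermediate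
14 | 8-methoxy-6-methylnaphthalen-1-ol | COc1cc(C)cc2cccc(O)c12 | intermediate
15 | [(8-methoxy-6-methylnaphthalen-1-yl)oxy](phenyl)-λ3-iodanyl trifluoroacetate | COc1cc(C)cc2cccc(OI(OC(=O)C(F)(F)F)c3ccccc3)c12 | intermediate
16 | (S)-N-{1-[2-(4-hydroxy-5-methoxy-7-methylnaphthalen-1-yl)-3,5-dimethoxyphenyl]propan-2-yl}acetamide | C[C@@H](Cc1cc(OC)cc(OC)c1-c1ccc(O)c2c(OC)cc(C)cc12)NC(C)=O | intermediate
17 | (S)-N-{1-[2-(4,5-dimethoxy-7-methylnaphthalen-1-yl)-3,5-dimethoxyphenyl]propan-2-yl}-N-methylacetamide | C[C@@H](Cc1cc(OC)cc(OC)c1-c1ccc(OC)c2c(OC)cc(C)cc12)N(C)C(C)=O | intermediate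
18 | (S)-5-(4,5-dimethoxy-7-methylnaphthalen-1-yl)-6,8-dimethoxy-1,2,3-trimethyl-3,4-dihydroisoquinolin-2-ium chloride | C[C@H]1Cc2c(-c3ccc(OC)c4c(OC)cc(C)cc34)c(OC)cc(OC)c2C(C)=[N+]1C.[Cl-] | intermediate
19 | (1R,3S)-5-(4,5-dimethoxy-7-methylnaphthalen-1-yl)-6,8-dimethoxy-1,2,3-trimethyl-1,2,3,4-tetrahydroisoquinoline | COc1cc(OC)c2c(c1-c1ccc(OC)c3c(OC)cc(C)cc13)C[C@H](C)N(C)[C@@H]2C | target

## Step count
- Total steps: 8.
- Longest linear sequence: 6 (steps 3, 4, 5, 6, 7, 8).

## Steps most likely to fail

**Step 6.**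
- Risks: homocoupling of 14 at C-4; further oxidation of 16; attack at naphthol C-2; attack from C-4 of 6.
- The fallback sets out from 14 and 6 and comes back at 17. It stores the reversed-polarity carbon in an isolable salt instead of generating it by oxidation in the presence of the product.
- 14 is iodinated para to the hydroxyl with N-iodosuccinimide in MeCN at 0 °C to give 4-iodo-8-methoxy-6-methylnaphthalen-1-ol F1.
- MeI/K2CO3 in acetone gives 1-iodo-4,5-dimethoxy-7-methylnaphthalene F2.
- Oxidation with mCPBA/TsOH·H2O in CH2Cl2–CF3CH2OH in the presence of mesitylene, then anion exchange with NaOTf, gives (4,5-dimethoxy-7-methylnaphthalen-1-yl)(2,4,6-trimethylphenyl)iodonium triflate F3.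
- This aryl cation equivalent arylates 6 at C-2 with Cu(OTf)2 (10 mol %) and 2,6-di-tert-butylpyridine in ClCH2CH2Cl at 60 °C. The reaction runs through an aryl species of trivalent copper, and the mesityl group stays on iodine. The product is (S)-N-{1-[2-(4,5-dimethoxy-7-methylnaphthalen-1-yl)-3,5-dimethoxyphenyl]propan-2-yl}acetamide F4.
- NaH/MeI in DMF then N-methylates F4 to 17.

**Step 8.**
- Risks: slow chloroiminium closure next to the bulky naphthyl group; von Braun-type loss of N-methyl; eroded cis selectivity.
- The fallback sets out from 6, uses 14, and comes back at 19. It builds the heterocycle before the biaryl bond.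
- 6 is cyclised with POCl3 in MeCN at 80 °C to (S)-6,8-dimethoxy-1,3-dimethyl-3,4-dihydroisoquinoline F5.
- NaBH4 in MeOH reduces F5 anti to the C-3 methyl to give (1R,3S)-6,8-dimethoxy-1,3-dimethyl-1,2,3,4-tetrahydroisoquinoline F6.
- Aqueous HCHO and NaBH(OAc)3 give (1R,3S)-6,8-dimethoxy-1,2,3-trimethyl-1,2,3,4-tetrahydroisoquinoline F7.
- F7 is protonated in the flask with CF3CO2H to shield the amine. It is then coupled at C-5 with 14 under the step 6 conditions to give 4-[(1R,3S)-6,8-dimethoxy-1,2,3-trimethyl-1,2,3,4-tetrahydroisoquinolin-5-yl]-8-methoxy-6-methylnaphthalen-1-ol F8.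
- NaH (1.05 equiv) and MeI (1.0 equiv) in DMF at 0 °C give 19, because the naphthoxide reacts faster than the hindered tertiary amine.

**Step 5.**
- Risks: isomerisation of the allyl group to the propenyl arene without closure; oligomerisation of the allyl anion.
- The fallback sets out from 9 and comes back at 14. It brings in the two missing ring carbons as a Michael acceptor.
- 9 is ortho-lithiated as in step 4 and quenched with MeI to give N,N-diethyl-2-methoxy-4,6-dimethylbenzamide F9.
- Lateral lithiation of the 6-methyl group with LiN(i-Pr)2 in THF at −78 °C is followed by addition of phenyl vinyl sulfoxide. A Michael addition–acylation cascade gives 8-methoxy-6-methyl-2-(phenylsulfinyl)-3,4-dihydronaphthalen-1(2H)-one F10 as a diastereomer mixture.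
- Heating F10 in toluene at 110 °C over CaCO3 causes sulfoxide syn elimination, and the resulting enone tautomerises to 14.

## Further compounds
F1 | step 6 | 4-iodo-8-methoxy-6-methylnaphthalen-1-ol | COc1cc(C)cc2c(I)ccc(O)c12
F2 | step 6 | 1-iodo-4,5-dimethoxy-7-methylnaphthalene | COc1ccc(I)c2cc(C)cc(OC)c12
F3 | step 6 | (4,5-dimethoxy-7-methylnaphthalen-1-yl)(2,4,6-trimethylphenyl)iodonium triflate | COc1ccc([I+]c3c(C)cc(C)cc3C)c2cc(C)cc(OC)c12.[O-]S(=O)(=O)C(F)(F)F
F4 | step 6 | (S)-N-{1-[2-(4,5-dimethoxy-7-methylnaphthalen-1-yl)-3,5-dimethoxyphenyl]propan-2-yl}acetamide | C[C@@H](Cc1cc(OC)cc(OC)c1-c1ccc(OC)c2c(OC)cc(C)cc12)NC(C)=O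
F5 | step 8 | (S)-6,8-dimethoxy-1,3-dimethyl-3,4-dihydroisoquinoline | C[C@H]1Cc2cc(OC)cc(OC)c2C(C)=N1
F6 | step 8 | (1R,3S)-6,8-dimethoxy-1,3-dimethyl-1,2,3,4-tetrahydroisoquinoline | C[C@H]1Cc2cc(OC)cc(OC)c2[C@@H](C)N1
F7 | step 8 | (1R,3S)-6,8-dimethoxy-1,2,3-trimethyl-1,2,3,4-tetrahydroisoquinoline | C[C@H]1Cc2cc(OC)cc(OC)c2[C@@H](C)N1C
F8 | step 8 | 4-[(1R,3S)-6,8-dimethoxy-1,2,3-trimethyl-1,2,3,4-tetrahydroisoquinolin-5-yl]-8-methoxy-6-methylnaphthalen-1-ol | C[C@H]1Cc2c(-c3ccc(O)c4c(OC)cc(C)cc34)c(OC)cc(OC)c2[C@@H](C)N1C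
F9 | step 5 | N,N-diethyl-2-methoxy-4,6-dimethylbenzamide | CCN(CC)C(=O)c1c(C)cc(C)cc1OC
F10 | step 5 | 8-methoxy-6-methyl-2-(phenylsulfinyl)-3,4-dihydronaphthalen-1(2H)-one | COc1cc(C)cc2c1C(=O)C(CC2)S(=O)c1ccccc1
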